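The route rests on cutting the bond between the side-chain CH2 and the hindered ketone carbon. The two side-chain ketones stand in a 1,6-relationship across CMe2–(CH2)3. They are therefore read as a cleaved 2,6,6-trimethylcyclohexene ring, and the ketone carbon is carried as the sp2 carbon of an enol triflate. The key step is hydroboration of a stereodefined 6-vinyl-1,2-dioxane followed by B-alkyl Suzuki–Miyaura coupling, which joins both halves in one flask. The quaternary dioxane carbon C6 sends boron to the terminal carbon, and no reagent harmful to the O–O bond or the ester is needed. Ozonolysis of the temporary ring then releases both ketones at once.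

Key step: step 11

Remark: acyclic intermediates are numbered as octanoates (C1 = ester carbon), and C3 and C6 become the ring carbons of the 1,2-dioxane. The C6 descriptor switches between S and R from 11 to 16 only because the CIP rank of its arm changes; the spatial arrangement stays the same.

Step 1
Reactants: 1 (E)-2-methylbut-2-en-1-ol
Product: 2 (E)-1-bromo-2-methylbut-2-ene
Conditions: PBr3 (0.4 equiv), Et2O, 0 °C
Reagents that add atoms: phosphorus tribromide, BrP(Br)Br
Why: SN2 bromination of a primary allylic alcohol through its phosphite ester should keep the E geometry of the trisubstituted alkene.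

Step 2
Reactants: 2 (E)-1-bromo-2-methylbut-2-ene; 3 methyl acetoacetate
Product: 4 methyl (E)-6-methyl-3-oxooct-6-enoate
Conditions: NaH, THF, 0 °C; n-BuLi, 0 °C; then 2, 0 °C to rt
Reagents that add atoms: none
Why: Double deprotonation makes the terminal carbon of the keto ester the most nucleophilic site (acetoacetate γ-alkylation), and it should displace the primary allylic bromide by SN2.

Step 3
Reactants: 4 methyl (E)-6-methyl-3-oxooct-6-enoate
Product: 5 methyl (3R,6E)-3-hydroxy-6-methyloct-6-enoate
Conditions: H2 (4 bar), RuCl2[(R)-BINAP] (0.5 mol%), MeOH, 50 °C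
Reagents that add atoms: none
Why: In this Noyori asymmetric hydrogenation of a β-keto ester, chelation of the keto ester to the (R)-BINAP ruthenium hydride sets C3 as R, and the isolated trisubstituted alkene has no directing group and should not be reduced.

Step 4
Reactants: 5 methyl (3R,6E)-3-hydroxy-6-methyloct-6-enoate
Product: 6 methyl (2R,3R,6E)-3-hydroxy-2,6-dimethyloct-6-enoate
Conditions: LiN(i-Pr)2 (2.2 equiv), THF, −78 to −20 °C; MeI, DMPU, −78 to 0 °C
Reagents that add atoms: iodomethane, CI
Why: In this Fráter–Seebach alkylation the chelated lithium alkoxide enolate is methylated on the face away from the C3 chain, so C2 is set anti to the hydroxyl group (2R,3R).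

Step 5
Reactants: 6 methyl (2R,3R,6E)-3-hydroxy-2,6-dimethyloct-6-enoate
Product: 7 methyl (2R,3R,6E)-2,6-dimethyl-3-(methylsulfonyloxy)oct-6-enoate
Conditions: MsCl, Et3N, CH2Cl2, −10 °C
Reagents that add atoms: methanesulfonyl chloride, CS(=O)(=O)Cl
Why: O-sulfonylation leaves the C3–O bond and its configuration untouched, and Et3N in the cold is too weak a base to trigger elimination.

Step 6
Reactants: 7 methyl (2R,3R,6E)-2,6-dimethyl-3-(methylsulfonyloxy)oct-6-enoate
Product: 8 methyl (2R,3R)-5-[(2R,3R)-2,3-dimethyloxiran-2-yl]-2-methyl-3-(methylsulfonyloxy)pentanoate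
Conditions: D-fructose-derived Shi ketone (30 mol%), KHSO5 (as 2KHSO5·KHSO4·K2SO4), K2CO3, Bu4NHSO4, aq. Na2B4O7 buffer, MeCN/CH2(OMe)2, 0 °C
Reagents that add atoms: potassium peroxymonosulfate, [K+].OOS(=O)(=O)[O-]
Why: In this Shi asymmetric epoxidation the chiral ketone/KHSO5 system transfers oxygen through a spiro transition state to one face of the E-trisubstituted alkene, setting C6 and C7 as R,R under reagent control while ester and mesylate stay inert.

Step 7
Reactants: 8 methyl (2R,3R)-5-[(2R,3R)-2,3-dimethyloxiran-2-yl]-2-methyl-3-(methylsulfonyloxy)pentanoate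
Product: 9 methyl (2R,3R,6S,7R)-6-hydroperoxy-7-hydroxy-2,6-dimethyl-3-(methylsulfonyloxy)octanoate
Conditions: anhydrous H2O2 in Et2O (10 equiv), H3PMo12O40 (3 mol%), 0 °C to rt
Reagents that add atoms: hydrogen peroxide, OO
Why: In this acid-catalysed perhydrolysis of an epoxide (borderline SN2), H2O2 attacks the activated oxirane from the back side at the tertiary carbon C6, which bears most of the positive charge, so C6 is inverted from R to S and the C7–O bond keeps its configuration.

Step 8
Reactants: 9 methyl (2R,3R,6S,7R)-6-hydroperoxy-7-hydroxy-2,6-dimethyl-3-(methylsulfonyloxy)octanoate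
Product: 10 methyl (2R)-2-{(3S,6S)-6-[(1R)-1-hydroxyethyl]-6-methyl-1,2-dioxan-3-yl}propanoate
Conditions: KOt-Bu (1.0 equiv), 18-crown-6, THF (0.01 M), −20 °C to rt
Reagents that add atoms: none
Why: In this intramolecular alkylation of a hydroperoxide (6-exo-tet SN2) the peroxy anion is the only base present and should displace the C3 mesylate with inversion (R to S) faster than the less acidic C7 hydroxyl reacts or bimolecular elimination occurs at high dilution.

Step 9
Reactants: 10 methyl (2R)-2-{(3S,6S)-6-[(1R)-1-hydroxyethyl]-6-methyl-1,2-dioxan-3-yl}propanoate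
Product: 11 methyl (2R)-2-[(3S,6S)-6-ethenyl-6-methyl-1,2-dioxan-3-yl]propanoate
Conditions: Burgess reagent (MeO2CN−SO2N+Et3), toluene, 55 °C
Reagents that add atoms: none
Why: In this Burgess dehydration the sulfamate of the C7 hydroxyl undergoes thermal syn elimination, and because C6 is quaternary only the methyl hydrogens are available, so only the vinyl group can form while C2, C3 and C6 stay untouched.

Step 10
Reactants: 12 2,2,6-trimethylcyclohexanone (racemic)
Product: 13 2,6,6-trimethylcyclohex-1-en-1-yl trifluoromethanesulfonate
Conditions: LiN(i-Pr)2, THF, −78 to 0 °C; PhNTf2, 0 °C to rt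
Reagents that add atoms: N-phenylbis(trifluoromethanesulfonimide), FC(F)(F)S(=O)(=O)N(c1ccccc1)S(=O)(=O)C(F)(F)F
Why: In this enolate O-triflation the ketone has a single α-hydrogen, so only one enolate can form, and its trapping on oxygen erases the stereocentre of the racemic ketone.

Step 11
Reactants: 11 methyl (2R)-2-[(3S,6S)-6-ethenyl-6-methyl-1,2-dioxan-3-yl]propanoate; 13 2,6,6-trimethylcyclohex-1-en-1-yl trifluoromethanesulfonate
Product: 15 methyl (2R)-2-{(3S,6R)-6-methyl-6-[2-(2,6,6-trimethylcyclohex-1-en-1-yl)ethyl]-1,2-dioxan-3-yl}propanoate, via B-alkyl-9-BBN borane 14 (not isolated)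
Conditions: 9-BBN-H, THF, 0 °C to rt; then 13, PdCl2(dppf)·CH2Cl2 (8 mol%), aq. K3PO4, DMF, 50 °C
Reagents that add atoms: 9-borabicyclo[3.3.1]nonane, B1C2CCCC1CCC2 (its boron unit is carried by 14 only)
Why: 9-BBN-H adds syn across the vinyl group with boron on the terminal carbon, aqueous phosphate activates borane 14 for transmetalation, zerovalent palladium inserts into the C–O bond of triflate 13, and alkyl transfer from boron followed by reductive elimination forges the CH2–C(sp2) bond. The closest known reaction type is the B-alkyl Suzuki–Miyaura coupling of enol triflates, and both hydrometallation and palladium-catalysed coupling are known to leave dialkyl peroxides intact. No ring is closed and no stereocentre is formed, and C2, C3 and C6 are not touched because the only base is aqueous phosphate. The step needs terminal regioselectivity, which the quaternary C6 next to the alkene secures and which also avoids a boron β to the peroxide oxygen, and it needs chemoselectivity for C=C over the ester, which 9-BBN-H provides at room temperature. It also needs survival of the O–O bond, which is helped by its saturated monocyclic setting between a tertiary and a secondary carbon and by the chelating dppf, which leaves no free phosphine. The crowding of the triflate carbon between CMe2 and the C-methyl group is offset by the unhindered primary borane, by the wide bite angle of dppf, which speeds reductive elimination over β-hydride elimination, and by gentle heating in DMF.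

Step 12
Reactants: 15 methyl (2R)-2-{(3S,6R)-6-methyl-6-[2-(2,6,6-trimethylcyclohex-1-en-1-yl)ethyl]-1,2-dioxan-3-yl}propanoate
Product: 16 diacarperoxide C, methyl (2R)-2-[(3S,6S)-6-(4,4-dimethyl-3,8-dioxononyl)-6-methyl-1,2-dioxan-3-yl]propanoate
Conditions: O3, CH2Cl2/MeOH, −78 °C; then Me2S, −78 °C to rt
Reagents that add atoms: ozone, [O-][O+]=O
Why: In this Criegee ozonolysis the tetrasubstituted ring alkene is the only C=C bond, and Me2S reduces the hydroperoxidic ozonolysis products but not the dialkyl peroxide of the 1,2-dioxane, so both ketones should appear with all three stereocentres untouched.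

Compound list
1 | (E)-2-methylbut-2-en-1-ol | OC/C(C)=C/C | starting material
2 | (E)-1-bromo-2-methylbut-2-ene | BrC/C(C)=C/C | intermediate
3 | methyl acetoacetate | COC(=O)CC(C)=O | starting material
4 | methyl (E)-6-methyl-3-oxooct-6-enoate | COC(=O)CC(=O)CC/C(C)=C/C | intermediate
5 | methyl (3R,6E)-3-hydroxy-6-methyloct-6-enoate | COC(=O)C[C@H](O)CC/C(C)=C/C | intermediate
6 | methyl (2R,3R,6E)-3-hydroxy-2,6-dimethyloct-6-enoate | COC(=O)[C@H](C)[C@H](O)CC/C(C)=C/C | intermediate
7 | methyl (2R,3R,6E)-2,6-dimethyl-3-(methylsulfonyloxy)oct-6-enoate | COC(=O)[C@H](C)[C@H](OS(C)(=O)=O)CC/C(C)=C/C | intermediate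
8 | methyl (2R,3R)-5-[(2R,3R)-2,3-dimethyloxiran-2-yl]-2-methyl-3-(methylsulfonyloxy)pentanoate | COC(=O)[C@H](C)[C@H](OS(C)(=O)=O)CC[C@]1(C)[C@@H](C)O1 | intermediate
9 | methyl (2R,3R,6S,7R)-6-hydroperoxy-7-hydroxy-2,6-dimethyl-3-(methylsulfonyloxy)octanoate | COC(=O)[C@H](C)[C@H](OS(C)(=O)=O)CC[C@@](C)([C@H](O)C)OO | intermediate
10 | methyl (2R)-2-{(3S,6S)-6-[(1R)-1-hydroxyethyl]-6-methyl-1,2-dioxan-3-yl}propanoate | COC(=O)[C@H](C)[C@@H]1CC[C@@](C)([C@H](O)C)OO1 | intermediate
11 | methyl (2R)-2-[(3S,6S)-6-ethenyl-6-methyl-1,2-dioxan-3-yl]propanoate | COC(=O)[C@H](C)[C@@H]1CC[C@@](C)(C=C)OO1 | intermediate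
12 | 2,2,6-trimethylcyclohexanone (racemic) | CC1CCCC(C)(C)C1=O | starting material
13 | 2,6,6-trimethylcyclohex-1-en-1-yl trifluoromethanesulfonate | CC1=C(OS(=O)(=O)C(F)(F)F)C(C)(C)CCC1 | intermediate
14 | methyl (2R)-2-{(3S,6R)-6-[2-(9-borabicyclo[3.3.1]nonan-9-yl)ethyl]-6-methyl-1,2-dioxan-3-yl}propanoate | COC(=O)[C@H](C)[C@@H]1CC[C@@](C)(CCB2C3CCCC2CCC3)OO1 | intermediate
15 | methyl (2R)-2-{(3S,6R)-6-methyl-6-[2-(2,6,6-trimethylcyclohex-1-en-1-yl)ethyl]-1,2-dioxan-3-yl}propanoate | COC(=O)[C@H](C)[C@@H]1CC[C@@](C)(CCC2=C(C)CCCC2(C)C)OO1 | intermediate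
16 | diacarperoxide C, methyl (2R)-2-[(3S,6S)-6-(4,4-dimethyl-3,8-dioxononyl)-6-methyl-1,2-dioxan-3-yl]propanoate | COC(=O)[C@H](C)[C@@H]1CC[C@@](C)(CCC(=O)C(C)(C)CCCC(C)=O)OO1 | target

Total step count: 12. Longest linear sequence: 11 steps (steps 1 to 9, 11 and 12).

Steps most likely to fail

1. Step 11. Oxidative addition and transmetalation at the doubly flanked triflate carbon may be slow. Protodeboronation, β-hydride elimination, hydrolysis of the triflate, 1,3-elimination of the activated borane or metal-induced cleavage of the O–O bond could then take over. The fallback sets out from 12 and from borane 14 and comes back at 16; it gives up the ring mask and makes the ketone directly by acyl cross-coupling. Ketone 12 is cleaved between C1 and C6 with O2 and catalytic Cu(NO3)2 in aqueous AcOH to 2,2-dimethyl-6-oxoheptanoic acid F1. This acid is condensed with thiophenol (DCC, DMAP, CH2Cl2) to S-phenyl 2,2-dimethyl-6-oxoheptanethioate F2. Borane 14, made from 11 as before, is then joined to F2 by Liebeskind–Srogl coupling [Pd2(dba)3, P(2-furyl)3, Cu(O2CC4H3S), Cs2CO3, THF, 45 °C]. This forms the same CH2–C(=O) bond and should give 16 without any ozonolysis.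

2. Step 8. Base-induced loss of methanesulfonate across C2–C3 may compete with substitution, and re-addition of the peroxy anion to the unsaturated ester would erode the configuration at C2 and C3. The fallback sets out from 9 and comes back at 10; it replaces substitution by a deliberate conjugate addition. DBU in CH2Cl2 at 0 °C removes the mesylate on purpose and should give methyl (2E,6S,7R)-6-hydroperoxy-7-hydroxy-2,6-dimethyloct-2-enoate F3. Et2NH in CF3CH2OH then triggers 6-exo-trig oxa-Michael closure through a chair with the enoate and the branched 1-hydroxyethyl group equatorial, which should favour the wanted C3 configuration. C2 arises from protonation of the ester enolate, so the C2 epimer has to be removed by chromatography before 10 is carried on.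

3. Step 9. Ionisation of the sulfamate at the neopentyl-type carbon C7, with a 1,2-shift from C6, may outrun the syn elimination. The fallback sets out from 10 and comes back at 11; it replaces dehydration by oxidation and hydrogenolysis of an enol triflate. Dess–Martin oxidation should give methyl (2R)-2-[(3S,6S)-6-acetyl-6-methyl-1,2-dioxan-3-yl]propanoate F4, whose ketone can enolise only toward its methyl group. KN(SiMe3)2 (1.0 equiv, THF, −78 °C) and PhNTf2 convert it into methyl (2R)-2-{(3S,6S)-6-methyl-6-[1-(trifluoromethylsulfonyloxy)ethenyl]-1,2-dioxan-3-yl}propanoate F5. Formate reduction [Pd(OAc)2, dppf, HCO2H, Et3N, DMF, 40 °C] then delivers 11.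

Further compounds
F1 | step 11 | 2,2-dimethyl-6-oxoheptanoic acid | CC(=O)CCCC(C)(C)C(=O)O
F2 | step 11 | S-phenyl 2,2-dimethyl-6-oxoheptanethioate | CC(=O)CCCC(C)(C)C(=O)Sc1ccccc1
F3 | step 8 | methyl (2E,6S,7R)-6-hydroperoxy-7-hydroxy-2,6-dimethyloct-2-enoate | COC(=O)/C(C)=C/CC[C@@](C)([C@H](O)C)OO
F4 | step 9 | methyl (2R)-2-[(3S,6S)-6-acetyl-6-methyl-1,2-dioxan-3-yl]propanoate | COC(=O)[C@H](C)[C@@H]1CC[C@@](C)(C(C)=O)OO1
F5 | step 9 | methyl (2R)-2-{(3S,6S)-6-methyl-6-[1-(trifluoromethylsulfonyloxy)ethenyl]-1,2-dioxan-3-yl}propanoate | COC(=O)[C@H](C)[C@@H]1CC[C@@](C)(C(=C)OS(=O)(=O)C(F)(F)F)OO1
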